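**Plan**
- Retrosynthesis: after global debenzylation/debromination, the pyran ring of the epiafzelechin unit (unit A) is cut at C4–C4a together with the interflavan bond C4(A)–C8(C). C4 thereby becomes the aldehyde carbon of open-chain aryl ether 22, and the lower half is dimer 9. Further cuts: O1–C2 of unit A (phenoxide + cis-glycidate), C4(B)–aryl (unit B cation + phloroglucinol), and C4(C)–C6(D).
- Enabling feature: C4 of unit A is a diarylmethine flanked by two phloroglucinol rings (C4a of unit A, C8 of unit C), which is the oxidation level of an aldehyde arylated twice. Before closure the aromatic ring of unit A is a 3,5-dibenzyloxyphenyl ether with unit B para to O1, so closure at an ortho carbon can only give the 4→6 linkage.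
- Forward order: (−)-epicatechin → benzylated, halogen-capped units; C–D dimer by 4→6 coupling (Br at C8 of D directs to C6, I at C8 of C is a removable cap); unit B + phloroglucinol; ether formation with the glycidate; aldehyde. Then the pyran ring of unit A is closed last and joined to C–D in one operation, followed by hydrogenolysis.
- Stereochemistry: the centres of units B, C and D come from (−)-epicatechin; C2/C3 of unit A from a Jacobsen epoxidation plus SN2 inversion; each C4 centre from attack on a flavan-4-yl cation anti to the C3 oxygen.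
- Helpers: Br at C8 of units A, B and D and I at C8 of unit C block unwanted sites; I is removed in step 7, the bromides in step 20.

Key step: step 19

Assumption: the target is read as epicatechin-(4β→6)-epiafzelechin-(4β→8)-epicatechin-(4β→6)-epicatechin, all units (2R,3R), all interflavan bonds 3,4-trans (units B, A, C, D from top to bottom); the sense of induction of the salen catalyst in step 14 is taken by analogy with cis-cinnamate esters.

**Step 1**
Reactants: 1 (−)-epicatechin
Product: 2 5,7,3',4'-tetra-O-benzyl-(−)-epicatechin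
Conditions: BnBr, K2CO3, DMF, rt
Reagents that add atoms: benzyl bromide, BrCc1ccccc1
Why: Williamson etherification under weak base should cap the four phenols and leave the less acidic 3-OH free, without base-induced C2 epimerisation.

**Step 2**
Reactants: 2 tetra-O-benzylepicatechin
Product: 3 3,5,7,3',4'-penta-O-benzylepicatechin
Conditions: NaH, BnBr, DMF, 0 °C to rt
Reagents that add atoms: benzyl bromide, BrCc1ccccc1
Why: Williamson etherification of the secondary alcohol, safe with strong base once no free phenol remains.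

**Step 3**
Reactants: 3 penta-O-benzylepicatechin
Product: 4 8-bromo-penta-O-benzylepicatechin
Conditions: NBS, CH2Cl2, −78 to 0 °C
Reagents that add atoms: N-bromosuccinimide, O=C1CCC(=O)N1Br
Why: electrophilic aromatic bromination should occur at C8, the most accessible activated position of the phloroglucinol ring, installing the blocking bromide.

**Step 4**
Reactants: 3 penta-O-benzylepicatechin
Product: 5 8-iodo-penta-O-benzylepicatechin
Conditions: NIS, CH2Cl2, −40 to 0 °C
Reagents that add atoms: N-iodosuccinimide, O=C1CCC(=O)N1I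
Why: electrophilic aromatic iodination at C8 by analogy with step 3 gives a cap that can later be removed in the presence of aryl bromides.

**Step 5**
Reactants: 5 8-iodo-penta-O-benzylepicatechin
Product: 6 8-iodo-4β-(2-ethoxyethoxy)-penta-O-benzylepicatechin
Conditions: DDQ, 2-ethoxyethanol, CH2Cl2, rt
Reagents that add atoms: 2-ethoxyethanol, CCOCCO
Why: DDQ benzylic oxidation (hydride abstraction at C4) gives the flavan-4-yl cation, which the alcohol should trap anti to the 3-benzyloxy group to set the 4β (3,4-trans) ether.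

**Step 6**
Reactants: 6 8-iodo-4β-(2-ethoxyethoxy)-penta-O-benzylepicatechin; 4 8-bromo-penta-O-benzylepicatechin (3 equiv)
Product: 7 deca-O-benzyl 8-iodoepicatechin-(4β→6)-8-bromoepicatechin
Conditions: TMSOTf (0.3 equiv), CH2Cl2, −78 to −40 °C, slow addition of 6
Reagents that add atoms: none
Why: Lewis-acid Friedel–Crafts interflavan coupling in which the cation from 6 should be attacked by C6 of 4 (C8 blocked by Br) anti to the 3-benzyloxy group, setting C4 of unit C as 4β, while the iodide keeps electrophile and product from acting as C8 nucleophiles.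

**Step 7**
Reactants: 7 iodo/bromo dimer
Product: 9 deca-O-benzyl epicatechin-(4β→6)-8-bromoepicatechin, via arylmagnesium chloride 8 (not isolated)
Conditions: i-PrMgCl·LiCl, THF, −20 to 0 °C; then MeOH
Reagents that add atoms: none
Why: iodine–magnesium exchange is much faster for the aryl iodide than for the aryl bromide, so protonation of the Grignard should free C8 of unit C and leave the bromide of unit D in place.

**Step 8**
Reactants: 4 8-bromo-penta-O-benzylepicatechin
Product: 10 8-bromo-4β-(2-ethoxyethoxy)-penta-O-benzylepicatechin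
Conditions: DDQ, 2-ethoxyethanol, CH2Cl2, rt
Reagents that add atoms: 2-ethoxyethanol, CCOCCO
Why: DDQ benzylic oxidation at C4 with alcohol capture anti to the 3-benzyloxy group, as in step 5.

**Step 9**
Reactants: 10 bromo-capped unit B electrophile; 11 phloroglucinol (5 equiv)
Product: 12 2-(8-bromo-penta-O-benzylepicatechin-4β-yl)benzene-1,3,5-triol
Conditions: BF3·OEt2 (0.5 equiv), THF/CH2Cl2, 0 °C to rt
Reagents that add atoms: none
Why: Friedel–Crafts capture of the flavan-4-yl cation by phloroglucinol, whose three ring carbons are equivalent, so only one constitution can form and attack anti to the 3-benzyloxy group should set C4 of unit B as 4β.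

**Step 10**
Reactants: 12 flavanyl-phloroglucinol
Product: 13 5-O-triisopropylsilyl ether of 12 (silyl on the hydroxyl para to the flavanyl group)
Conditions: TIPSCl (1.05 equiv), imidazole, DMF, −20 to 0 °C
Reagents that add atoms: triisopropylsilyl chloride, CC(C)[Si](Cl)(C(C)C)C(C)C
Why: silylation with a bulky silyl chloride should select the one phenol that has no ortho substituent over the two flanked by the flavan-4-yl group.

**Step 11**
Reactants: 13 mono-silyl ether
Product: 14 1,3-di-O-benzyl-5-O-triisopropylsilyl derivative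
Conditions: BnBr, Cs2CO3, MeCN, rt
Reagents that add atoms: benzyl bromide, BrCc1ccccc1
Why: Williamson benzylation of the two remaining phenols under conditions an aryl triisopropylsilyl ether should tolerate.

**Step 12**
Reactants: 14 silyl ether
Product: 15 3,5-bis(benzyloxy)-4-(8-bromo-penta-O-benzylepicatechin-4β-yl)phenol
Conditions: TBAF, AcOH, THF, 0 °C
Reagents that add atoms: none
Why: fluoride-mediated desilylation frees the single phenol that will become O1 of unit A.

**Step 13**
Reactants: 16 4-(benzyloxy)benzaldehyde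
Product: 17 ethyl (Z)-3-[4-(benzyloxy)phenyl]prop-2-enoate
Conditions: ethyl (diphenoxyphosphoryl)acetate, NaH, THF, −78 to 0 °C
Reagents that add atoms: ethyl 2-(diphenoxyphosphoryl)acetate, CCOC(=O)CP(=O)(Oc1ccccc1)Oc1ccccc1
Why: Ando-type Horner–Wadsworth–Emmons olefination with a diaryl phosphonate should be Z-selective for aromatic aldehydes.

**Step 14**
Reactants: 17 (Z)-cinnamate
Product: 18 ethyl (2S,3S)-3-[4-(benzyloxy)phenyl]oxirane-2-carboxylate (cis)
Conditions: NaOCl (aq, buffered), (S,S)-N,N'-bis(3,5-di-tert-butylsalicylidene)-1,2-cyclohexanediaminomanganese chloride (trivalent manganese, 5 mol%), 4-phenylpyridine N-oxide, CH2Cl2, 4 °C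
Reagents that add atoms: sodium hypochlorite, [Na+].[O-]Cl
Why: Jacobsen–Katsuki epoxidation of a cis-cinnamate ester, in which the chiral salen catalyst selects the alkene face and thereby sets both epoxide carbons.

**Step 15**
Reactants: 15 phenol; 18 cis-glycidate (1.5 equiv)
Product: 19 ethyl (2S,3R)-3-aryloxy-3-[4-(benzyloxy)phenyl]-2-hydroxypropanoate (aryl = 3,5-bis(benzyloxy)-4-(8-bromo-penta-O-benzylepicatechin-4β-yl)phenyl)
Conditions: Cs2CO3 (0.3 equiv), DMF, 50 °C
Reagents that add atoms: none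
Why: base-catalysed SN2 opening of the glycidic ester by the phenoxide at benzylic C3 should proceed with inversion, so the cis-epoxide gives the syn aryloxy alcohol (future C2 = R, future C3 retained).

**Step 16**
Reactants: 19 hydroxy ester
Product: 20 2-O-benzyl ether of 19
Conditions: BnBr, Ag2O, CH2Cl2, rt, dark
Reagents that add atoms: benzyl bromide, BrCc1ccccc1
Why: silver-oxide-mediated benzylation works without strong base and should avoid epimerisation and β-elimination of the aryloxide.

**Step 17**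
Reactants: 20 benzyl ether
Product: 21 monobromide of 20 (Br ortho to the ether oxygen on the central phloroglucinol ring)
Conditions: NBS (1.0 equiv), CH2Cl2, −78 to −20 °C
Reagents that add atoms: N-bromosuccinimide, O=C1CCC(=O)N1Br
Why: electrophilic aromatic bromination should hit the most electron-rich ring at one of its two equivalent free positions, installing the future C8 cap of unit A and leaving one ortho carbon for ring closure.

**Step 18**
Reactants: 21 bromo ester
Product: 22 (2S,3R)-3-aryloxy-2-(benzyloxy)-3-[4-(benzyloxy)phenyl]propanal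
Conditions: i-Bu2AlH, toluene/CH2Cl2, −78 °C; Rochelle salt work-up; used crude
Reagents that add atoms: none
Why: half-reduction of an α-alkoxy ester, whose chelated aluminium hemiacetal should be stable at −78 °C and release the aldehyde only on work-up.

**Step 19**
Reactants: 22 aldehyde (1.0 equiv); 9 C–D dimer (1.2 equiv)
Product: 24 nonadeca-O-benzyl 8-bromoepicatechin-(4β→6)-8-bromoepiafzelechin-(4β→8)-epicatechin-(4β→6)-8-bromoepicatechin, via flavan-4-ol 23 (not isolated)
Conditions: BF3·OEt2 (0.5 equiv), 4 Å molecular sieves, CH2Cl2, −78 to −30 °C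
Reagents that add atoms: none
Why: Proposed new method: BF3 activation of the aldehyde should trigger a 6-exo-trig Friedel–Crafts hydroxyalkylation by the only free carbon ortho to the ether oxygen (C4–C4a bond), closing the pyran ring of unit A as flavan-4-ol 23; the same acid then ionises 23 to the flavan-4-yl cation (stabilised by O1, 5-OBn and 7-OBn), which is intercepted by C8 of the upper unit of dimer 9 (C4–C8 bond). The closest known reaction types are the acid cyclisation of 3-aryloxypropanals to chroman-4-ols and the Lewis-acid coupling of flavan-3,4-diols or 4-alkoxyflavans with flavan-3-ol nucleophiles; the new element is running them in tandem so that one aldehyde carbon is arylated twice and becomes C4. The new stereocentre C4 is controlled by the neighbouring C3 benzyloxy group: with the 2-aryl group equatorial and the 3-benzyloxy group axial in the half-chair cation, the nucleophile should add anti to the C3–O bond and give the 3,4-trans (4β) product, as is the rule for 2,3-cis flavan-4-yl cations, while C2 and C3 are carried in unchanged. Site selectivity in 9 is secured by the bromide at C8 of unit D and the intrinsic C8-over-C6 preference of the upper unit, and the 4→6 attachment of unit B follows from its position para to the ether oxygen. The bromine caps at C8 of units A and B leave electrophile and product without a reactive nucleophilic site, so a near-equimolar union should be possible, and the intramolecular closure should outrun attack of 9 on the aldehyde, which would in any case converge on the same constitution.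

**Step 20**
Reactants: 24 protected tribromo tetramer
Product: 25 epicatechin-(4β→6)-epiafzelechin-(4β→8)-epicatechin-(4β→6)-epicatechin (target)
Conditions: H2, Pd(OH)2/C, Et3N, THF/MeOH/H2O, rt
Reagents that add atoms: none
Why: catalytic hydrogenolysis should cleave all nineteen benzyl ethers and the three aryl bromides (amine traps HBr) without touching the stereocentres or the interflavan bonds.

**Compound list**
1 | (−)-epicatechin, (2R,3R) | O[C@@H]1Cc2c(O)cc(O)cc2O[C@@H]1c1ccc(O)c(O)c1 | starting material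
2 | 5,7,3',4'-tetra-O-benzyl-(−)-epicatechin | O[C@@H]1Cc2c(OCc3ccccc3)cc(OCc3ccccc3)cc2O[C@@H]1c1ccc(OCc2ccccc2)c(OCc2ccccc2)c1 | intermediate
3 | 3,5,7,3',4'-penta-O-benzylepicatechin | c1ccccc1CO[C@@H]1Cc2c(OCc3ccccc3)cc(OCc3ccccc3)cc2O[C@@H]1c1ccc(OCc2ccccc2)c(OCc2ccccc2)c1 | intermediate
4 | 8-bromo-penta-O-benzylepicatechin | c1ccccc1CO[C@@H]1Cc2c(OCc3ccccc3)cc(OCc3ccccc3)c(Br)c2O[C@@H]1c1ccc(OCc2ccccc2)c(OCc2ccccc2)c1 | intermediate
5 | 8-iodo-penta-O-benzylepicatechin | c1ccccc1CO[C@@H]1Cc2c(OCc3ccccc3)cc(OCc3ccccc3)c(I)c2O[C@@H]1c1ccc(OCc2ccccc2)c(OCc2ccccc2)c1 | intermediate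
6 | 8-iodo-4β-(2-ethoxyethoxy)-penta-O-benzylepicatechin (2,3-cis, 3,4-trans) | CCOCCO[C@H]1c2c(OCc3ccccc3)cc(OCc3ccccc3)c(I)c2O[C@H](c2ccc(OCc3ccccc3)c(OCc3ccccc3)c2)[C@@H]1OCc1ccccc1 | intermediate
7 | deca-O-benzyl 8-iodoepicatechin-(4β→6)-8-bromoepicatechin (I at C8 of upper unit C, Br at C8 of lower unit D) | c1([C@H]2c3c(OCc9ccccc9)cc(OCc9ccccc9)c(I)c3O[C@H](c3ccc(OCc9ccccc9)c(OCc9ccccc9)c3)[C@@H]2OCc9ccccc9)c(OCc9ccccc9)c(Br)c2c(c1OCc9ccccc9)C[C@@H](OCc9ccccc9)[C@@H](c1ccc(OCc9ccccc9)c(OCc9ccccc9)c1)O2 | intermediate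
8 | C8 magnesium chloride of the upper unit of the dimer | c1([C@H]2c3c(OCc9ccccc9)cc(OCc9ccccc9)c([Mg]Cl)c3O[C@H](c3ccc(OCc9ccccc9)c(OCc9ccccc9)c3)[C@@H]2OCc9ccccc9)c(OCc9ccccc9)c(Br)c2c(c1OCc9ccccc9)C[C@@H](OCc9ccccc9)[C@@H](c1ccc(OCc9ccccc9)c(OCc9ccccc9)c1)O2 | intermediate
9 | deca-O-benzyl epicatechin-(4β→6)-8-bromoepicatechin | c1([C@H]2c3c(OCc9ccccc9)cc(OCc9ccccc9)cc3O[C@H](c3ccc(OCc9ccccc9)c(OCc9ccccc9)c3)[C@@H]2OCc9ccccc9)c(OCc9ccccc9)c(Br)c2c(c1OCc9ccccc9)C[C@@H](OCc9ccccc9)[C@@H](c1ccc(OCc9ccccc9)c(OCc9ccccc9)c1)O2 | intermediate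
10 | 8-bromo-4β-(2-ethoxyethoxy)-penta-O-benzylepicatechin | CCOCCO[C@H]1c2c(OCc3ccccc3)cc(OCc3ccccc3)c(Br)c2O[C@H](c2ccc(OCc3ccccc3)c(OCc3ccccc3)c2)[C@@H]1OCc1ccccc1 | intermediate
11 | phloroglucinol | Oc1cc(O)cc(O)c1 | starting material
12 | 2-(8-bromo-penta-O-benzylepicatechin-4β-yl)benzene-1,3,5-triol | Oc1cc(O)c([C@H]4c5c(OCc9ccccc9)cc(OCc9ccccc9)c(Br)c5O[C@H](c5ccc(OCc9ccccc9)c(OCc9ccccc9)c5)[C@@H]4OCc9ccccc9)c(O)c1 | intermediate
13 | 5-O-triisopropylsilyl ether of 12 | CC(C)[Si](C(C)C)(C(C)C)Oc1cc(O)c([C@H]4c5c(OCc9ccccc9)cc(OCc9ccccc9)c(Br)c5O[C@H](c5ccc(OCc9ccccc9)c(OCc9ccccc9)c5)[C@@H]4OCc9ccccc9)c(O)c1 | intermediate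
14 | 1,3-di-O-benzyl-5-O-triisopropylsilyl derivative | CC(C)[Si](C(C)C)(C(C)C)Oc1cc(OCc9ccccc9)c([C@H]4c5c(OCc9ccccc9)cc(OCc9ccccc9)c(Br)c5O[C@H](c5ccc(OCc9ccccc9)c(OCc9ccccc9)c5)[C@@H]4OCc9ccccc9)c(OCc9ccccc9)c1 | intermediate
15 | 3,5-bis(benzyloxy)-4-(8-bromo-penta-O-benzylepicatechin-4β-yl)phenol | Oc1cc(OCc9ccccc9)c([C@H]4c5c(OCc9ccccc9)cc(OCc9ccccc9)c(Br)c5O[C@H](c5ccc(OCc9ccccc9)c(OCc9ccccc9)c5)[C@@H]4OCc9ccccc9)c(OCc9ccccc9)c1 | intermediate
16 | 4-(benzyloxy)benzaldehyde | O=Cc1ccc(OCc2ccccc2)cc1 | starting material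
17 | ethyl (Z)-3-[4-(benzyloxy)phenyl]prop-2-enoate | CCOC(=O)/C=C\c1ccc(OCc2ccccc2)cc1 | intermediate
18 | ethyl (2S,3S)-3-[4-(benzyloxy)phenyl]oxirane-2-carboxylate (cis) | CCOC(=O)[C@H]1O[C@H]1c1ccc(OCc2ccccc2)cc1 | intermediate
19 | ethyl (2S,3R)-3-aryloxy-3-[4-(benzyloxy)phenyl]-2-hydroxypropanoate | CCOC(=O)[C@@H](O)[C@H](Oc1cc(OCc9ccccc9)c([C@H]4c5c(OCc9ccccc9)cc(OCc9ccccc9)c(Br)c5O[C@H](c5ccc(OCc9ccccc9)c(OCc9ccccc9)c5)[C@@H]4OCc9ccccc9)c(OCc9ccccc9)c1)c1ccc(OCc9ccccc9)cc1 | intermediate
20 | 2-O-benzyl ether of 19 | CCOC(=O)[C@@H](OCc9ccccc9)[C@H](Oc1cc(OCc9ccccc9)c([C@H]4c5c(OCc9ccccc9)cc(OCc9ccccc9)c(Br)c5O[C@H](c5ccc(OCc9ccccc9)c(OCc9ccccc9)c5)[C@@H]4OCc9ccccc9)c(OCc9ccccc9)c1)c1ccc(OCc9ccccc9)cc1 | intermediate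
21 | ring-brominated ester (Br ortho to the ether oxygen) | CCOC(=O)[C@@H](OCc9ccccc9)[C@H](Oc1c(Br)c(OCc9ccccc9)c([C@H]4c5c(OCc9ccccc9)cc(OCc9ccccc9)c(Br)c5O[C@H](c5ccc(OCc9ccccc9)c(OCc9ccccc9)c5)[C@@H]4OCc9ccccc9)c(OCc9ccccc9)c1)c1ccc(OCc9ccccc9)cc1 | intermediate
22 | (2S,3R)-aldehyde | O=C[C@@H](OCc9ccccc9)[C@H](Oc1c(Br)c(OCc9ccccc9)c([C@H]4c5c(OCc9ccccc9)cc(OCc9ccccc9)c(Br)c5O[C@H](c5ccc(OCc9ccccc9)c(OCc9ccccc9)c5)[C@@H]4OCc9ccccc9)c(OCc9ccccc9)c1)c1ccc(OCc9ccccc9)cc1 | intermediate
23 | 8-bromo flavan-4-ol of unit A carrying unit B at C6 (both C4 epimers; 2R,3R) | c9ccccc9COc1ccc([C@H]2Oc3c(Br)c(OCc9ccccc9)c([C@H]4c5c(OCc9ccccc9)cc(OCc9ccccc9)c(Br)c5O[C@H](c5ccc(OCc9ccccc9)c(OCc9ccccc9)c5)[C@@H]4OCc9ccccc9)c(OCc9ccccc9)c3C(O)[C@H]2OCc9ccccc9)cc1 | intermediate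
24 | nonadeca-O-benzyl tribromo tetramer (Br at C8 of units B, A and D) | c9ccccc9COc1ccc([C@H]2Oc3c(Br)c(OCc9ccccc9)c([C@H]4c5c(OCc9ccccc9)cc(OCc9ccccc9)c(Br)c5O[C@H](c5ccc(OCc9ccccc9)c(OCc9ccccc9)c5)[C@@H]4OCc9ccccc9)c(OCc9ccccc9)c3[C@H](c3c(OCc9ccccc9)cc(OCc9ccccc9)c4c3O[C@H](c3ccc(OCc9ccccc9)c(OCc9ccccc9)c3)[C@H](OCc9ccccc9)[C@H]4c3c(OCc9ccccc9)c(Br)c4c(c3OCc9ccccc9)C[C@@H](OCc9ccccc9)[C@@H](c3ccc(OCc9ccccc9)c(OCc9ccccc9)c3)O4)[C@H]2OCc9ccccc9)cc1 | intermediate
25 | CNP0103636.1, epicatechin-(4β→6)-epiafzelechin-(4β→8)-epicatechin-(4β→6)-epicatechin | Oc1ccc([C@H]2Oc3cc(O)c([C@H]4c5c(O)cc(O)cc5O[C@H](c5ccc(O)c(O)c5)[C@@H]4O)c(O)c3[C@H](c3c(O)cc(O)c4c3O[C@H](c3ccc(O)c(O)c3)[C@H](O)[C@H]4c3c(O)cc4c(c3O)C[C@@H](O)[C@@H](c3ccc(O)c(O)c3)O4)[C@H]2O)cc1 | target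

**Totals and risks**
Total step count: 20. Longest linear sequence: 14 steps (steps 1, 2, 3, 8, 9, 10, 11, 12, 15, 16, 17, 18, 19, 20).

Steps most likely to fail:

1. Step 19 (Proposed new method). The ring closure may be too slow, so that dimer 9 attacks the activated aldehyde first, the acyclic benzylic aryl ether ionises, or the α-alkoxy aldehyde epimerises; capture of the cation may also be poorly site-selective. Fallback with known chemistry, setting out from arylmagnesium chloride 8 (made from 7 as in step 7) and aldehyde 22: addition of the Grignard reagent to the aldehyde in THF at −40 °C should give the diaryl-substituted secondary carbinol F1 (both C4 epimers), in which the C4–C8 bond is already in place at the right carbon. Treatment of carbinol F1 with BF3·OEt2 in CH2Cl2 at −40 °C should ionise the doubly ortho-oxygenated benzylic alcohol, and the free ortho carbon of the bromo-dibenzyloxyphenyl ether should close the pyran ring by intramolecular Friedel–Crafts alkylation (acid cyclisation of 3-aryloxy-1-arylpropanols to 4-arylchromans). The 3,4-trans product with the C4 aryl group quasi-axial is expected to be favoured, and the sequence returns to the route at 24.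

2. Step 15. SN2 attack at the hindered cis-epoxide carbon may be slow and be overtaken by acyl transfer from the ester to the phenoxide or by β-elimination of the product. Fallback, setting out from glycidate 18 and phenol 15: NaBH4 in EtOH at 0 °C should reduce the ester to the cis-epoxy alcohol F2. Base-mediated opening of epoxy alcohol F2 by the phenoxide of 15 at the benzylic carbon (NaOH, aqueous t-BuOH, 60 °C; aryloxide opening of 3-arylglycidols) should give diol F3 with inversion. Selective oxidation of the primary alcohol of diol F3 (TEMPO, catalytic NaOCl, NaClO2, MeCN/phosphate buffer) should give hydroxy acid F4, and EtI/KHCO3 in DMF should return to the route at 19.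

3. Step 10. Discrimination between the para and the two ortho phenols may be poor, or bis-silylation may occur. Fallback, setting out from electrophile 10: the phenols are differentiated before the C–C bond is made. Commercial 3,5-bis(benzyloxy)phenol is silylated (TIPSCl, imidazole, DMF) to silyl ether F5. BF3·OEt2-mediated Friedel–Crafts coupling of 10 with silyl ether F5 (3 equiv, CH2Cl2, −78 to −40 °C) should favour the carbon between the two benzyloxy groups, para to the bulky silyloxy group, and return to the route directly at 14; regioisomers would be removed by chromatography.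

**Further compounds**
F1 | step 19 | secondary carbinol from Grignard 8 and aldehyde 22 (C4 epimers) | OC(c3c(OCc9ccccc9)cc(OCc9ccccc9)c4c3O[C@H](c3ccc(OCc9ccccc9)c(OCc9ccccc9)c3)[C@H](OCc9ccccc9)[C@H]4c3c(OCc9ccccc9)c(Br)c4c(c3OCc9ccccc9)C[C@@H](OCc9ccccc9)[C@@H](c3ccc(OCc9ccccc9)c(OCc9ccccc9)c3)O4)[C@@H](OCc9ccccc9)[C@H](Oc1c(Br)c(OCc9ccccc9)c([C@H]4c5c(OCc9ccccc9)cc(OCc9ccccc9)c(Br)c5O[C@H](c5ccc(OCc9ccccc9)c(OCc9ccccc9)c5)[C@@H]4OCc9ccccc9)c(OCc9ccccc9)c1)c1ccc(OCc9ccccc9)cc1
F2 | step 15 | [(2R,3S)-3-[4-(benzyloxy)phenyl]oxiran-2-yl]methanol (cis) | OC[C@H]1O[C@H]1c1ccc(OCc2ccccc2)cc1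
F3 | step 15 | (2R,3R)-3-aryloxy-3-[4-(benzyloxy)phenyl]propane-1,2-diol | OC[C@@H](O)[C@H](Oc1cc(OCc9ccccc9)c([C@H]4c5c(OCc9ccccc9)cc(OCc9ccccc9)c(Br)c5O[C@H](c5ccc(OCc9ccccc9)c(OCc9ccccc9)c5)[C@@H]4OCc9ccccc9)c(OCc9ccccc9)c1)c1ccc(OCc9ccccc9)cc1
F4 | step 15 | (2S,3R)-3-aryloxy-3-[4-(benzyloxy)phenyl]-2-hydroxypropanoic acid | OC(=O)[C@@H](O)[C@H](Oc1cc(OCc9ccccc9)c([C@H]4c5c(OCc9ccccc9)cc(OCc9ccccc9)c(Br)c5O[C@H](c5ccc(OCc9ccccc9)c(OCc9ccccc9)c5)[C@@H]4OCc9ccccc9)c(OCc9ccccc9)c1)c1ccc(OCc9ccccc9)cc1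
F5 | step 10 | [3,5-bis(benzyloxy)phenoxy]triisopropylsilane | CC(C)[Si](C(C)C)(C(C)C)Oc1cc(OCc2ccccc2)cc(OCc2ccccc2)c1
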